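**Plan**

1. Retrosynthesis: the three phenols are first masked as MOM ethers; then two bonds are cut together, C2–C5' (benzofuran C2 to chroman C5') and O1–C2 of the furan ring, giving ethynylphenol 8 and aryl triflate 17.
2. Enabling feature: O1–C2=C3–C3a of the furan is a latent 2-ethynylphenol, so C2 can arrive as a terminal alkyne carbon. A linear sp carbon is slim enough to reach C5', which sits between the C4' methylene and the C6' prenyl group, and the C7a oxygen then closes the furan onto the new alkyne.
3. Ethynylphenol 8 comes from 2,4,6-trihydroxybenzaldehyde: the C7–C(CH3)2 bond is made by aromatic Claisen rearrangement of the symmetric 4-O-prenyl ether (the formyl carbon blocks the para position), and the formyl group is homologated to the alkyne.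
4. Triflate 17 comes from phloroglucinol: the pyran ring by isoprene annulation, the C6'–prenyl bond by directed ortho metalation between two MOM ethers, and the C5'–O bond kept as the triflate.
5. Forward order of rings: both benzene rings are bought, the pyran ring closes in step 7, the furan ring closes in step 13 together with the fragment union, and step 14 frees the phenols.
6. Stereochemistry: the target has no stereocentre and no configured double bond; all control is regiochemical (symmetry, chelation, steric differentiation of hydroxyls).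

Key step: step 13

Remark: unprimed locants refer to the benzofuran, primed locants to the chroman; prenyl = 3-methylbut-2-en-1-yl, MOM = methoxymethyl; no SMILES needs a stereodescriptor.

**Route**

Step 1
Reactants: 1 2,4,6-trihydroxybenzaldehyde
Product: 2 2,6-dihydroxy-4-[(3-methylbut-2-en-1-yl)oxy]benzaldehyde
Conditions: prenyl bromide (1.0 equiv), K2CO3 (1.0 equiv), acetone, 0 °C to rt
Reagents that add atoms: prenyl bromide (1-bromo-3-methylbut-2-ene), CC(C)=CCBr
Why: Williamson etherification; the 4-hydroxyl, para to the formyl group and not hydrogen-bonded, is the most acidic, so one equivalent of base and halide should alkylate it while the two chelated ortho hydroxyls remain.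

Step 2
Reactants: 2 2,6-dihydroxy-4-[(3-methylbut-2-en-1-yl)oxy]benzaldehyde
Product: 4 2,4,6-trihydroxy-3-(2-methylbut-3-en-2-yl)benzaldehyde, via ortho-dienone 3 (not isolated)
Conditions: EtOH/H2O 4:1, 120 °C, sealed tube, argon
Reagents that add atoms: none
Why: Aromatic Claisen rearrangement; the [3,3] shift delivers the inverted allyl unit to either of the two equivalent ortho carbons (dienone 3, then enolization), the formyl-bearing para carbon prevents a following Cope shift to a linear prenyl group, and the mirror symmetry of 2 allows only one regioisomer.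

Step 3
Reactants: 4 2,4,6-trihydroxy-3-(2-methylbut-3-en-2-yl)benzaldehyde
Product: 5 2-hydroxy-4,6-bis(methoxymethoxy)-3-(2-methylbut-3-en-2-yl)benzaldehyde
Conditions: MOMCl (2.1 equiv), i-Pr2NEt, CH2Cl2, 0 °C
Reagents that add atoms: chloromethyl methyl ether (MOMCl), COCCl
Why: Selective MOM ether formation; the non-chelated 4-hydroxyl and the unhindered 6-hydroxyl should react, whereas the 2-hydroxyl, hydrogen-bonded to the formyl oxygen and flanked by the quaternary carbon, should stay free.

Step 4
Reactants: 5 2-hydroxy-4,6-bis(methoxymethoxy)-3-(2-methylbut-3-en-2-yl)benzaldehyde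
Product: 6 2-(allyloxy)-4,6-bis(methoxymethoxy)-3-(2-methylbut-3-en-2-yl)benzaldehyde
Conditions: allyl bromide, K2CO3, DMF, 50 °C
Reagents that add atoms: allyl bromide, C=CCBr
Why: Williamson etherification of the remaining chelated phenol under more forcing conditions masks the future furan oxygen during the homologation.

Step 5
Reactants: 6 2-(allyloxy)-4,6-bis(methoxymethoxy)-3-(2-methylbut-3-en-2-yl)benzaldehyde
Product: 7 3-(allyloxy)-2-ethynyl-1,5-bis(methoxymethoxy)-4-(2-methylbut-3-en-2-yl)benzene
Conditions: Ohira–Bestmann reagent, K2CO3, MeOH, rt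
Reagents that add atoms: dimethyl (1-diazo-2-oxopropyl)phosphonate (Ohira–Bestmann reagent), COP(=O)(OC)C(=[N+]=[N-])C(C)=O
Why: Seyferth–Gilbert homologation in the Ohira–Bestmann variant converts the formyl group into the terminal alkyne under mild base that leaves allyl and MOM ethers untouched.

Step 6
Reactants: 7 3-(allyloxy)-2-ethynyl-1,5-bis(methoxymethoxy)-4-(2-methylbut-3-en-2-yl)benzene
Product: 8 2-ethynyl-3,5-bis(methoxymethoxy)-6-(2-methylbut-3-en-2-yl)phenol
Conditions: Pd(PPh3)4 (2 mol %), morpholine, THF, rt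
Reagents that add atoms: none
Why: Tsuji–Trost-type deallylation; zerovalent palladium ionizes only the aryl allyl ether and morpholine captures the allyl unit, so the alkyne, the 1,1-dimethylallyl group and the MOM ethers should survive.

Step 7
Reactants: 9 phloroglucinol (benzene-1,3,5-triol)
Product: 11 2,2-dimethylchroman-5,7-diol, via 2-prenylphloroglucinol 10 (not isolated)
Conditions: isoprene, 85% H3PO4, xylene, 30 °C, excess of 9
Reagents that add atoms: isoprene (2-methylbuta-1,3-diene), C=CC(C)=C
Why: Acid-catalysed Friedel–Crafts prenylation of the symmetric triol followed by Markovnikov addition of the adjacent hydroxyl to the trisubstituted alkene closes the pyran ring (6-endo mode), and the excess of 9 limits double annulation.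

Step 8
Reactants: 11 2,2-dimethylchroman-5,7-diol
Product: 12 5,7-bis(methoxymethoxy)-2,2-dimethylchroman
Conditions: MOMCl (2.5 equiv), i-Pr2NEt, CH2Cl2, 40 °C
Reagents that add atoms: chloromethyl methyl ether (MOMCl), COCCl
Why: MOM ether formation at both phenols installs groups that protect the oxygens and direct the following metalation.

Step 9
Reactants: 12 5,7-bis(methoxymethoxy)-2,2-dimethylchroman
Product: 14 5,7-bis(methoxymethoxy)-2,2-dimethyl-6-(3-methylbut-2-en-1-yl)chroman, via 6-lithiochroman 13 (not isolated)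
Conditions: n-BuLi, TMEDA, THF, 0 °C; then CuI (10 mol %), prenyl bromide, −78 °C to rt
Reagents that add atoms: prenyl bromide (1-bromo-3-methylbut-2-ene), CC(C)=CCBr
Why: Directed ortho metalation should occur at C6, the carbon flanked by two chelating MOM ethers, in preference to C8, and copper-catalysed SN2 allylation of the aryllithium should give the linear prenyl arene.

Step 10
Reactants: 14 5,7-bis(methoxymethoxy)-2,2-dimethyl-6-(3-methylbut-2-en-1-yl)chroman
Product: 15 2,2-dimethyl-6-(3-methylbut-2-en-1-yl)chroman-5,7-diol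
Conditions: 3 M HCl (aq), MeOH, 40 °C
Reagents that add atoms: none
Why: Acid-catalysed acetal methanolysis removes both MOM groups under conditions too mild to add a phenol to the prenyl double bond.

Step 11
Reactants: 15 2,2-dimethyl-6-(3-methylbut-2-en-1-yl)chroman-5,7-diol
Product: 16 7-(methoxymethoxy)-2,2-dimethyl-6-(3-methylbut-2-en-1-yl)chroman-5-ol
Conditions: MOMCl (1.0 equiv), i-Pr2NEt, CH2Cl2, −20 °C
Reagents that add atoms: chloromethyl methyl ether (MOMCl), COCCl
Why: Selective MOM ether formation; the 7-hydroxyl has one ortho substituent, whereas the 5-hydroxyl is flanked by the C4 methylene and the prenyl group, so the less hindered oxygen should react first.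

Step 12
Reactants: 16 7-(methoxymethoxy)-2,2-dimethyl-6-(3-methylbut-2-en-1-yl)chroman-5-ol
Product: 17 7-(methoxymethoxy)-2,2-dimethyl-6-(3-methylbut-2-en-1-yl)chroman-5-yl trifluoromethanesulfonate
Conditions: Tf2O, pyridine, CH2Cl2, 0 °C
Reagents that add atoms: trifluoromethanesulfonic anhydride (Tf2O), O=S(=O)(OS(=O)(=O)C(F)(F)F)C(F)(F)F
Why: Sulfonylation of the hindered phenol turns the C5–O bond into a leaving group for oxidative addition.

Step 13
Reactants: 8 2-ethynyl-3,5-bis(methoxymethoxy)-6-(2-methylbut-3-en-2-yl)phenol; 17 7-(methoxymethoxy)-2,2-dimethyl-6-(3-methylbut-2-en-1-yl)chroman-5-yl trifluoromethanesulfonate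
Product: 19 5-[4,6-bis(methoxymethoxy)-7-(2-methylbut-3-en-2-yl)benzofuran-2-yl]-7-(methoxymethoxy)-2,2-dimethyl-6-(3-methylbut-2-en-1-yl)chroman, via 2-(arylethynyl)phenol 18 (not isolated)
Conditions: PdCl2(MeCN)2 (5 mol %), XPhos (15 mol %), Cs2CO3 (2.5 equiv), MeCN, 80 °C, slow addition of 8
Reagents that add atoms: none
Why: Zerovalent palladium bearing XPhos inserts into the C5'–O bond of triflate 17, the cesium acetylide of 8 is transferred to palladium and reductive elimination forms the C(sp)–C(aryl) bond of tolane 18, whose phenoxide then adds across the alkyne. The closest known reaction type is the one-pot Sonogashira coupling–cycloisomerization of 2-ethynylphenols with aryl halides or triflates to 2-arylbenzofurans, here in its copper-free form. The furan ring closes in the 5-endo-dig mode: O1 attacks the aryl-bearing alkyne carbon (future C2) and the resulting C3 carbanion or C3–palladium bond is protonated. No stereocentre is formed. The step needs regioselective ring closure, secured because the only free hydroxyl is the one between the alkyne-bearing carbon and the quaternary carbon while the other two ring oxygens are MOM ethers; it also needs coupling at a carbon with two ortho substituents, for which the linear alkyne, the bulky electron-rich phosphine and the slow addition of 8 (which also limits alkyne self-coupling and premature cyclization of 8) are chosen.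

Step 14
Reactants: 19 5-[4,6-bis(methoxymethoxy)-7-(2-methylbut-3-en-2-yl)benzofuran-2-yl]-7-(methoxymethoxy)-2,2-dimethyl-6-(3-methylbut-2-en-1-yl)chroman
Product: 20 Artopetelin C
Conditions: 3 M HCl (aq), MeOH/THF, 40 °C
Reagents that add atoms: none
Why: Acid-catalysed methanolysis of the three phenolic MOM acetals under mild conditions should release the triol without acid-induced addition of the phenols to the prenyl or 1,1-dimethylallyl double bonds.

**Compound list**

1 | 2,4,6-trihydroxybenzaldehyde | O=Cc1c(O)cc(O)cc1O | starting material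
2 | 2,6-dihydroxy-4-[(3-methylbut-2-en-1-yl)oxy]benzaldehyde | O=Cc1c(O)cc(OCC=C(C)C)cc1O | intermediate
3 | 2,6-dihydroxy-3-(2-methylbut-3-en-2-yl)-4-oxocyclohexa-1,5-diene-1-carbaldehyde (ortho-dienone) | O=CC1=C(O)C(C(C)(C)C=C)C(=O)C=C1O | intermediate
4 | 2,4,6-trihydroxy-3-(2-methylbut-3-en-2-yl)benzaldehyde | O=Cc1c(O)cc(O)c(C(C)(C)C=C)c1O | intermediate
5 | 2-hydroxy-4,6-bis(methoxymethoxy)-3-(2-methylbut-3-en-2-yl)benzaldehyde | O=Cc1c(OCOC)cc(OCOC)c(C(C)(C)C=C)c1O | intermediate
6 | 2-(allyloxy)-4,6-bis(methoxymethoxy)-3-(2-methylbut-3-en-2-yl)benzaldehyde | O=Cc1c(OCOC)cc(OCOC)c(C(C)(C)C=C)c1OCC=C | intermediate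
7 | 3-(allyloxy)-2-ethynyl-1,5-bis(methoxymethoxy)-4-(2-methylbut-3-en-2-yl)benzene | C#Cc1c(OCOC)cc(OCOC)c(C(C)(C)C=C)c1OCC=C | intermediate
8 | 2-ethynyl-3,5-bis(methoxymethoxy)-6-(2-methylbut-3-en-2-yl)phenol | C#Cc1c(OCOC)cc(OCOC)c(C(C)(C)C=C)c1O | intermediate
9 | phloroglucinol (benzene-1,3,5-triol) | Oc1cc(O)cc(O)c1 | starting material
10 | 2-(3-methylbut-2-en-1-yl)benzene-1,3,5-triol (2-prenylphloroglucinol) | CC(C)=CCc1c(O)cc(O)cc1O | intermediate
11 | 2,2-dimethylchroman-5,7-diol | CC1(C)CCc2c(O)cc(O)cc2O1 | intermediate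
12 | 5,7-bis(methoxymethoxy)-2,2-dimethylchroman | CC1(C)CCc2c(OCOC)cc(OCOC)cc2O1 | intermediate
13 | [5,7-bis(methoxymethoxy)-2,2-dimethylchroman-6-yl]lithium | [Li]c1c(OCOC)cc2OC(C)(C)CCc2c1OCOC | intermediate
14 | 5,7-bis(methoxymethoxy)-2,2-dimethyl-6-(3-methylbut-2-en-1-yl)chroman | CC1(C)CCc2c(OCOC)c(CC=C(C)C)c(OCOC)cc2O1 | intermediate
15 | 2,2-dimethyl-6-(3-methylbut-2-en-1-yl)chroman-5,7-diol | CC1(C)CCc2c(O)c(CC=C(C)C)c(O)cc2O1 | intermediate
16 | 7-(methoxymethoxy)-2,2-dimethyl-6-(3-methylbut-2-en-1-yl)chroman-5-ol | CC1(C)CCc2c(O)c(CC=C(C)C)c(OCOC)cc2O1 | intermediate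
17 | 7-(methoxymethoxy)-2,2-dimethyl-6-(3-methylbut-2-en-1-yl)chroman-5-yl trifluoromethanesulfonate | CC1(C)CCc2c(OS(=O)(=O)C(F)(F)F)c(CC=C(C)C)c(OCOC)cc2O1 | intermediate
18 | 2-{[7-(methoxymethoxy)-2,2-dimethyl-6-(3-methylbut-2-en-1-yl)chroman-5-yl]ethynyl}-3,5-bis(methoxymethoxy)-6-(2-methylbut-3-en-2-yl)phenol | C=CC(C)(C)c1c(O)c(C#Cc2c(CC=C(C)C)c(OCOC)cc3OC(C)(C)CCc23)c(OCOC)cc1OCOC | intermediate
19 | 5-[4,6-bis(methoxymethoxy)-7-(2-methylbut-3-en-2-yl)benzofuran-2-yl]-7-(methoxymethoxy)-2,2-dimethyl-6-(3-methylbut-2-en-1-yl)chroman | C=CC(C)(C)c1c(OCOC)cc(OCOC)c2cc(-c3c(CC=C(C)C)c(OCOC)cc4c3CCC(C)(C)O4)oc12 | intermediate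
20 | Artopetelin C (2-[7-hydroxy-2,2-dimethyl-6-(3-methylbut-2-en-1-yl)chroman-5-yl]-7-(2-methylbut-3-en-2-yl)benzofuran-4,6-diol) | C=CC(C)(C)c1c(O)cc(O)c2cc(-c3c(CC=C(C)C)c(O)cc4c3CCC(C)(C)O4)oc12 | target

**Step count and risks**

Total step count: 14. Longest linear sequence: 8 steps (steps 1–6, 13, 14; the branch of steps 7–12, 13, 14 is equally long).

Steps most likely to fail:

1. Step 13. What may go wrong: ring closure of 8 to the C2-unsubstituted benzofuran ahead of the coupling, or slow oxidative addition at the electron-rich triflate carbon with two ortho substituents, so that the alkyne oligomerizes instead. Fallback: setting out from 8, the ring closure is carried out on purpose (CuI 10 mol %, Et3N, DMF, 60 °C) to give 4,6-bis(methoxymethoxy)-7-(2-methylbut-3-en-2-yl)benzofuran F1. Its C2–H is zincated with TMPZnCl·LiCl (THF, 25 °C) to [4,6-bis(methoxymethoxy)-7-(2-methylbut-3-en-2-yl)benzofuran-2-yl]zinc chloride F2. Negishi coupling of this zinc reagent with 17 (Pd(OAc)2, SPhos, THF, 60 °C) comes back to the route at 19.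

2. Step 2. What may go wrong: heterolysis of the allylic C–O bond in the hot protic medium (loss of the prenyl group or its return to carbon as a linear unit) and addition of a flanking hydroxyl to the new vinyl group. Fallback: setting out from 2, both hydroxyls are silylated (TBSCl, imidazole, DMF, 40 °C) to 2,6-bis(tert-butyldimethylsilyloxy)-4-[(3-methylbut-2-en-1-yl)oxy]benzaldehyde F3. The rearrangement is then run on this non-acidic ether in an aprotic basic medium (N,N-diethylaniline, 180 °C) to 2,6-bis(tert-butyldimethylsilyloxy)-4-hydroxy-3-(2-methylbut-3-en-2-yl)benzaldehyde F4. Desilylation with TBAF (THF, 0 °C) comes back to the route at 4.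

3. Step 3. What may go wrong: poor discrimination between the two hydroxyls next to the formyl group, or over-alkylation of all three hydroxyls. Fallback: setting out from 2, one equivalent of MOMCl (i-Pr2NEt, CH2Cl2, 0 °C) gives 2-hydroxy-6-(methoxymethoxy)-4-[(3-methylbut-2-en-1-yl)oxy]benzaldehyde F5, in which the second hydroxyl is locked in the chelate. Claisen rearrangement (N,N-diethylaniline, 180 °C) should be steered by the bond fixation of the chelate ring to the carbon next to the free hydroxyl, giving 2,4-dihydroxy-6-(methoxymethoxy)-3-(2-methylbut-3-en-2-yl)benzaldehyde F6. MOM protection of its non-chelated 4-hydroxyl (MOMCl, i-Pr2NEt, CH2Cl2, 0 °C) comes back to the route at 5.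

**Further compounds**

F1 | step 13 | 4,6-bis(methoxymethoxy)-7-(2-methylbut-3-en-2-yl)benzofuran | C=CC(C)(C)c1c(OCOC)cc(OCOC)c2ccoc12
F2 | step 13 | [4,6-bis(methoxymethoxy)-7-(2-methylbut-3-en-2-yl)benzofuran-2-yl]zinc chloride | C=CC(C)(C)c1c(OCOC)cc(OCOC)c2cc([Zn]Cl)oc12
F3 | step 2 | 2,6-bis(tert-butyldimethylsilyloxy)-4-[(3-methylbut-2-en-1-yl)oxy]benzaldehyde | O=Cc1c(O[Si](C)(C)C(C)(C)C)cc(OCC=C(C)C)cc1O[Si](C)(C)C(C)(C)C
F4 | step 2 | 2,6-bis(tert-butyldimethylsilyloxy)-4-hydroxy-3-(2-methylbut-3-en-2-yl)benzaldehyde | O=Cc1c(O[Si](C)(C)C(C)(C)C)cc(O)c(C(C)(C)C=C)c1O[Si](C)(C)C(C)(C)C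
F5 | step 3 | 2-hydroxy-6-(methoxymethoxy)-4-[(3-methylbut-2-en-1-yl)oxy]benzaldehyde | O=Cc1c(O)cc(OCC=C(C)C)cc1OCOC
F6 | step 3 | 2,4-dihydroxy-6-(methoxymethoxy)-3-(2-methylbut-3-en-2-yl)benzaldehyde | O=Cc1c(OCOC)cc(O)c(C(C)(C)C=C)c1O
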